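The route rests on cutting C5–C10 and C8–C9. In ring B the C6 ketone, flanked by C5–H and the C7=C8 alkene, is read as the trace of a 2-siloxydiene C5=C6(OSi)–C7=C8. C9=C10 is an E-enoyl imide, and C1–C4, the rest of ring A, is the tether between them. One copper–bis(oxazoline)-catalysed intramolecular Diels–Alder reaction of the acyclic (3S)-siloxytriene imide 20 closes rings A and B together and sets C5, C8, C9 and the quaternary C10. The surviving C6=C7 enol ether is later dehydrogenated to the enone, which erases C8. Only C3 is set earlier, by asymmetric reverse prenylation of an aldehyde cut from methyl geranate.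

Key step: step 11

Remark on the chemistry: drimane numbering is used throughout. CIP analysis of the target gives 3S,5S,9R,10S, a trans-decalin with C10–CH3 and C9–CH2OAr cis and the C3 hydroxyl axial, anti to C10–CH3.

Assumption: (+)-Ipc2BH (Ipc = isopinocampheyl) is the known crystalline reagent from (−)-α-pinene and BH3·SMe2, and the copper catalyst is made beforehand from CuCl2, AgSbF6 and the ligand. Neither preparation is counted as a step.

Step 1
Reactants: 1 methyl geranate (methyl (2E)-3,7-dimethylocta-2,6-dienoate)
Product: 3 methyl (2E)-3-methyl-6-oxohex-2-enoate, via secondary ozonide 2 (not isolated)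
Conditions: O3 (1 equiv, Sudan Red 7B end point), CH2Cl2, −78 °C; then Me2S, −78 °C → rt
Reagents that add atoms: ozone, [O-][O+]=O
Why: Chemoselective ozonolysis (Criegee mechanism) in which the electron-rich trisubstituted alkene reacts far faster with electrophilic ozone than the conjugated enoate, and reduction of the ozonide with Me2S stops at the aldehyde carbon that becomes C3.

Step 2
Reactants: 3 methyl (2E)-3-methyl-6-oxohex-2-enoate; 4 3-methylbuta-1,2-diene
Product: 7 methyl (2E,6S)-6-hydroxy-3,7,7-trimethylnona-2,8-dienoate, via prenyldiisopinocampheylborane 5 (not isolated), via homoallyl borinate 6 (not isolated)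
Conditions: (+)-Ipc2BH, 4, THF, −25 °C; then 3, Et2O, −78 °C; then NaBO3·4H2O, THF–H2O, rt
Reagents that add atoms: none
Why: Brown allylboration in its reverse-prenyl form, in which hydroboration of the allene gives the 3,3-dimethylallylborane, this adds through its γ-carbon in a closed chair transition state so that C4 arrives as the gem-dimethyl quaternary carbon, and the isopinocampheyl groups derived from (−)-α-pinene direct attack to the Re face of the aldehyde, which sets (3S).

Step 3
Reactants: 7 methyl (2E,6S)-6-hydroxy-3,7,7-trimethylnona-2,8-dienoate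
Product: 8 methyl (2E,6S)-6-[(tert-butyldimethylsilyl)oxy]-3,7,7-trimethylnona-2,8-dienoate
Conditions: TBSOTf, 2,6-lutidine, CH2Cl2, 0 °C
Reagents that add atoms: tert-butyldimethylsilyl triflate, CC(C)(C)[Si](C)(C)OS(=O)(=O)C(F)(F)F
Why: Silyl ether formation with the reactive silyl triflate, which is needed for this neopentyl-type secondary alcohol, gives a group that survives base, hydride, oxidants and Lewis acid and leaves C3 untouched.

Step 4
Reactants: 8 methyl (2E,6S)-6-[(tert-butyldimethylsilyl)oxy]-3,7,7-trimethylnona-2,8-dienoate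
Product: 10 methyl (2E,6S)-6-[(tert-butyldimethylsilyl)oxy]-9-hydroxy-3,7,7-trimethylnon-2-enoate, via B-alkyl-9-BBN adduct 9 (not isolated)
Conditions: 9-BBN, THF, 0 °C → rt; then NaBO3·4H2O, H2O, rt
Reagents that add atoms: sodium perborate, [Na+].[Na+].O[B-]1(O)OO[B-](O)(O)OO1
Why: Hydroboration–oxidation in which the bulky 9-BBN adds anti-Markovnikov to the monosubstituted vinyl group only, ignores the electron-poor trisubstituted enoate and the ester, and the nearly neutral perborate turns the C6–B bond into the C6 alcohol.

Step 5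
Reactants: 10 methyl (2E,6S)-6-[(tert-butyldimethylsilyl)oxy]-9-hydroxy-3,7,7-trimethylnon-2-enoate
Product: 11 methyl (2E,6S)-6-[(tert-butyldimethylsilyl)oxy]-3,7,7-trimethyl-9-oxonon-2-enoate
Conditions: Dess–Martin periodinane (DMP), CH2Cl2, 0 °C → rt
Reagents that add atoms: none
Why: Dess–Martin oxidation converts the primary alcohol into the C6 aldehyde without over-oxidation and without touching the silyl ether or the enoate.

Step 6
Reactants: 11 methyl (2E,6S)-6-[(tert-butyldimethylsilyl)oxy]-3,7,7-trimethyl-9-oxonon-2-enoate; 12 (E)-1-bromoprop-1-ene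
Product: 14 methyl (2E,6S,10E)-6-[(tert-butyldimethylsilyl)oxy]-9-hydroxy-3,7,7-trimethyldodeca-2,10-dienoate (both epimers at the new carbinol carbon, drimane C6), via (E)-prop-1-enyllithium 13 (not isolated)
Conditions: 12, t-BuLi (2 equiv), Et2O, −78 °C; cannulated (1.05 equiv) into 11, THF, −78 °C; then aq NH4Cl
Reagents that add atoms: none
Why: Bromine–lithium exchange proceeds with retention of the E geometry, and the 1,2-addition of the alkenyllithium to the aldehyde at −78 °C is much faster than attack on the hindered conjugated ester, while the uncontrolled carbinol centre is removed again in step 8.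

Step 7
Reactants: 14 methyl (2E,6S,10E)-6-[(tert-butyldimethylsilyl)oxy]-9-hydroxy-3,7,7-trimethyldodeca-2,10-dienoate
Product: 15 (2E,6S,10E)-6-[(tert-butyldimethylsilyl)oxy]-9-hydroxy-3,7,7-trimethyldodeca-2,10-dienoic acid (epimer mixture at C9 of the chain)
Conditions: LiOH·H2O, THF–MeOH–H2O, 45 °C; then 1 M HCl to pH 4, 0 °C
Reagents that add atoms: lithium hydroxide, [Li+].[OH-]
Why: Ester saponification is done at the allylic alcohol stage, before any base-sensitive enone exists, and the hindered secondary silyl ether and the E-enoate geometry tolerate warm LiOH.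

Step 8
Reactants: 15 (2E,6S,10E)-6-[(tert-butyldimethylsilyl)oxy]-9-hydroxy-3,7,7-trimethyldodeca-2,10-dienoic acid
Product: 16 (2E,6S,10E)-6-[(tert-butyldimethylsilyl)oxy]-3,7,7-trimethyl-9-oxododeca-2,10-dienoic acid
Conditions: DMP, CH2Cl2, 0 °C → rt
Reagents that add atoms: none
Why: Dess–Martin oxidation of the allylic alcohol tolerates the free carboxylic acid, merges both epimers into the single E-propenyl ketone and so installs the C6 carbonyl.

Step 9
Reactants: 16 (2E,6S,10E)-6-[(tert-butyldimethylsilyl)oxy]-3,7,7-trimethyl-9-oxododeca-2,10-dienoic acid; 17 oxazolidin-2-one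
Product: 19 3-[(2E,6S,10E)-6-[(tert-butyldimethylsilyl)oxy]-3,7,7-trimethyl-9-oxododeca-2,10-dienoyl]oxazolidin-2-one, via mixed pivalic anhydride 18 (not isolated)
Conditions: PivCl, Et3N, THF, −20 °C; then LiCl, 17, rt
Reagents that add atoms: none
Why: N-acylation through a mixed anhydride (LiCl/Et3N protocol) works because the lithium-activated oxazolidinone attacks the less hindered enoyl carbonyl of the anhydride, and no strong base is present that could harm the enone or deconjugate the enoate.

Step 10
Reactants: 19 3-[(2E,6S,10E)-6-[(tert-butyldimethylsilyl)oxy]-3,7,7-trimethyl-9-oxododeca-2,10-dienoyl]oxazolidin-2-one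
Product: 20 3-[(2E,6S,8Z,10E)-6,9-bis[(tert-butyldimethylsilyl)oxy]-3,7,7-trimethyldodeca-2,8,10-trienoyl]oxazolidin-2-one
Conditions: TBSOTf (1.3 equiv), Et3N (2 equiv), CH2Cl2, −78 → 0 °C; cold aq NaHCO3, Et3N-deactivated silica
Reagents that add atoms: tert-butyldimethylsilyl triflate, CC(C)(C)[Si](C)(C)OS(=O)(=O)C(F)(F)F
Why: Soft enolisation (silyl triflate plus tertiary amine) silylates the more Lewis-basic enone oxygen, Et3N then removes an α′-proton at C5 to give the cross-conjugated 2-siloxydiene, the Z geometry follows because quaternary C4 turns away from the propenyl group, and the imide, a much poorer silyl acceptor, is left alone.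

Step 11
Reactants: 20 3-[(2E,6S,8Z,10E)-6,9-bis[(tert-butyldimethylsilyl)oxy]-3,7,7-trimethyldodeca-2,8,10-trienoyl]oxazolidin-2-one
Product: 21 3-{[(1R,2R,4aS,6S,8aR)-4,6-bis[(tert-butyldimethylsilyl)oxy]-2,5,5,8a-tetramethyl-1,2,4a,5,6,7,8,8a-octahydronaphthalen-1-yl]carbonyl}oxazolidin-2-one (drimane numbering 3S,5S,8R,9R,10R; trans-fused; C8–CH3, C9–acyl and C10–CH3 all cis; C3–OTBS axial)
Conditions: [Cu((S,S)-t-Bu-box)](SbF6)2 (15 mol %; box = 2,2′-(propane-2,2-diyl)bis(4-tert-butyl-4,5-dihydrooxazole)), 4 Å MS, CH2Cl2, −20 °C → rt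
Reagents that add atoms: none
Why: The cationic divalent copper complex binds both imide carbonyls in a square-planar chelate, holds the enoyl unit s-cis and lowers its LUMO, so that the electron-rich diene C5=C6–C7=C8 adds suprafacially to C9=C10 in a normal-demand, strongly asynchronous [4+2] cycloaddition in which C5–C10 runs ahead of C8–C9 (at the limit a Mukaiyama–Michael addition followed by closure of the copper enolate onto the O-silylated enone, which needs no silyl transfer). The closest known reaction types are the copper–bis(oxazoline)-catalysed intramolecular Diels–Alder reaction of trienoyl oxazolidinones and the Lewis-acid Diels–Alder reaction of hindered 2-siloxydienes, and the hexafluoroantimonate salt is preferred to Cu(OTf)2 because the β,β-disubstituted enoate needs the more electrophilic metal centre. Ring B closes as the cyclohexene of the [4+2] event itself, and ring A closes in the same act as a six-membered carbocycle because the four-atom tether C1–C4 links diene terminus C5 to dienophile carbon C10 (type 1 mode, 1,7,9-decatriene pattern, chair-like tether). For C9 and C10 the tert-butyl groups of the (S,S)-ligand shield the Si face at C9, so the diene bonds to the Re face, and the E-enoate geometry is carried into the cis relation of C10–CH3 and the C9 acyl group; for C5 the endo position of the chelated acyl group together with the Z-enol ether (C4 on the outside of the diene) puts C5–H anti to C10–CH3, the trans fusion; for C8 the E-propenyl methyl, also outside, ends cis to the acyl group. The step needs one enoate face, endo orientation and one regiochemistry: the face comes from the ligand, endo from overlap with the chelated imide and from the chair tether, and the regiochemistry is fixed twice, by the tether and by the large HOMO coefficient at C5 meeting the β-carbon C10. The resident C3 centre must place its silyloxy group axial, which costs little because an equatorial group would be gauche to both C4 methyls, so reagent control should prevail and the minor enantiomer of 20 should end up in a separable diastereomer.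

Step 12
Reactants: 21 cycloadduct imide (drimane numbering 3S,5S,8R,9R,10R)
Product: 22 [(1R,2S,4aS,6S,8aS)-4,6-bis[(tert-butyldimethylsilyl)oxy]-2,5,5,8a-tetramethyl-1,2,4a,5,6,7,8,8a-octahydronaphthalen-1-yl]methanol (the C11 alcohol)
Conditions: LiBH4, H2O (1 equiv), Et2O, 0 °C
Reagents that add atoms: none
Why: Reductive cleavage of an N-acyloxazolidinone with water-modified LiBH4, the variant that favours hydride delivery to the exocyclic carbonyl of hindered imides, gives the primary C11 alcohol without touching either silyl group and without enolising C9.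

Step 13
Reactants: 22 the C11 alcohol; 23 umbelliferone (7-hydroxycoumarin)
Product: 24 7-{[(1R,2S,4aS,6S,8aS)-4,6-bis[(tert-butyldimethylsilyl)oxy]-2,5,5,8a-tetramethyl-1,2,4a,5,6,7,8,8a-octahydronaphthalen-1-yl]methoxy}chromen-2-one
Conditions: 23, PPh3, DIAD, toluene–THF, 0 → 50 °C
Reagents that add atoms: none
Why: Mitsunobu etherification works because the acidic phenol protonates the betaine and its phenoxide displaces the alkoxyphosphonium group at the primary, non-stereogenic C11, while the neutral medium spares the silyl enol ether.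

Step 14
Reactants: 24 the coumarin ether with the C6=C7 silyl enol ether
Product: 25 7-{[(1R,4aS,6S,8aS)-6-[(tert-butyldimethylsilyl)oxy]-2,5,5,8a-tetramethyl-4-oxo-1,4,4a,5,6,7,8,8a-octahydronaphthalen-1-yl]methoxy}chromen-2-one
Conditions: Pd(OAc)2 (1.1 equiv), MeCN, rt → 40 °C
Reagents that add atoms: none
Why: In the Saegusa–Ito oxidation divalent palladium replaces silicon to give the C7-bound oxo-π-allyl species on the open face anti to the C8 and C10 methyl groups and therefore syn to C8–H, so syn β-hydride elimination places the alkene at C7=C8, deletes the C8 centre, and the position of the enol ether fixes the regiochemistry.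

Step 15
Reactants: 25 the 3-O-TBS ether of the target
Product: 26 ferocaulidin, 7-{[(1R,4aS,6S,8aS)-6-hydroxy-2,5,5,8a-tetramethyl-4-oxo-1,4,4a,5,6,7,8,8a-octahydronaphthalen-1-yl]methoxy}chromen-2-one
Conditions: HF·pyridine, MeCN, 0 °C → rt (polypropylene vessel)
Reagents that add atoms: none
Why: Acidic fluoride desilylation removes the hindered C3 silyl ether with retention at C3, and it is chosen over basic fluoride because C9–H is vinylogously acidic, so base could expel the coumarin oxide or epimerise C5.

Compound list
1 | methyl geranate | COC(=O)/C=C(\C)CCC=C(C)C | starting material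
2 | secondary ozonide of the 6,7-alkene of 1 | COC(=O)/C=C(\C)CCC1OOC(C)(C)O1 | intermediate
3 | methyl (2E)-3-methyl-6-oxohex-2-enoate | COC(=O)/C=C(\C)CCC=O | intermediate
4 | 3-methylbuta-1,2-diene | CC(C)=C=C | starting material
5 | (3-methylbut-2-enyl)diisopinocampheylborane, Ipc from (−)-α-pinene | CC(C)=CCB([C@H]1C[C@H]2C[C@@H]([C@@H]1C)C2(C)C)[C@H]1C[C@H]2C[C@@H]([C@@H]1C)C2(C)C | intermediate
6 | diisopinocampheylborinate of alcohol 7 | C=CC(C)(C)[C@@H](OB([C@H]1C[C@H]2C[C@@H]([C@@H]1C)C2(C)C)[C@H]1C[C@H]2C[C@@H]([C@@H]1C)C2(C)C)CC/C(C)=C/C(=O)OC | intermediate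
7 | methyl (2E,6S)-6-hydroxy-3,7,7-trimethylnona-2,8-dienoate | C=CC(C)(C)[C@@H](O)CC/C(C)=C/C(=O)OC | intermediate
8 | methyl (2E,6S)-6-(TBSO)-3,7,7-trimethylnona-2,8-dienoate | C=CC(C)(C)[C@@H](O[Si](C)(C)C(C)(C)C)CC/C(C)=C/C(=O)OC | intermediate
9 | B-alkyl-9-BBN adduct of 8 | C1CC2CCCC(C1)B2CCC(C)(C)[C@@H](O[Si](C)(C)C(C)(C)C)CC/C(C)=C/C(=O)OC | intermediate
10 | methyl (2E,6S)-6-(TBSO)-9-hydroxy-3,7,7-trimethylnon-2-enoate | OCCC(C)(C)[C@@H](O[Si](C)(C)C(C)(C)C)CC/C(C)=C/C(=O)OC | intermediate
11 | methyl (2E,6S)-6-(TBSO)-3,7,7-trimethyl-9-oxonon-2-enoate | O=CCC(C)(C)[C@@H](O[Si](C)(C)C(C)(C)C)CC/C(C)=C/C(=O)OC | intermediate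
12 | (E)-1-bromoprop-1-ene | C/C=C/Br | starting material
13 | (E)-prop-1-enyllithium | C/C=C/[Li] | intermediate
14 | methyl (2E,6S,10E)-6-(TBSO)-9-hydroxy-3,7,7-trimethyldodeca-2,10-dienoate, carbinol epimers | C/C=C/C(O)CC(C)(C)[C@@H](O[Si](C)(C)C(C)(C)C)CC/C(C)=C/C(=O)OC | intermediate
15 | (2E,6S,10E)-6-(TBSO)-9-hydroxy-3,7,7-trimethyldodeca-2,10-dienoic acid, carbinol epimers | C/C=C/C(O)CC(C)(C)[C@@H](O[Si](C)(C)C(C)(C)C)CC/C(C)=C/C(=O)O | intermediate
16 | (2E,6S,10E)-6-(TBSO)-3,7,7-trimethyl-9-oxododeca-2,10-dienoic acid | C/C=C/C(=O)CC(C)(C)[C@@H](O[Si](C)(C)C(C)(C)C)CC/C(C)=C/C(=O)O | intermediate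
17 | oxazolidin-2-one | O=C1NCCO1 | starting material
18 | mixed pivalic anhydride of 16 | C/C=C/C(=O)CC(C)(C)[C@@H](O[Si](C)(C)C(C)(C)C)CC/C(C)=C/C(=O)OC(=O)C(C)(C)C | intermediate
19 | keto imide, 3-[(2E,6S,10E)-6-(TBSO)-3,7,7-trimethyl-9-oxododeca-2,10-dienoyl]oxazolidin-2-one | C/C=C/C(=O)CC(C)(C)[C@@H](O[Si](C)(C)C(C)(C)C)CC/C(C)=C/C(=O)N1CCOC1=O | intermediate
20 | siloxytriene imide (3S; E enoate, Z enol ether, E propenyl) | C/C=C/C(O[Si](C)(C)C(C)(C)C)=C/C(C)(C)[C@@H](O[Si](C)(C)C(C)(C)C)CC/C(C)=C/C(=O)N1CCOC1=O | intermediate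
21 | trans-fused cycloadduct with C6 silyl enol ether and C9 acyl oxazolidinone | C[C@@H]1C=C(O[Si](C)(C)C(C)(C)C)[C@@H]2C(C)(C)[C@@H](O[Si](C)(C)C(C)(C)C)CC[C@@]2(C)[C@@H]1C(=O)N1CCOC1=O | intermediate
22 | C11 alcohol | C[C@@H]1C=C(O[Si](C)(C)C(C)(C)C)[C@@H]2C(C)(C)[C@@H](O[Si](C)(C)C(C)(C)C)CC[C@@]2(C)[C@@H]1CO | intermediate
23 | umbelliferone | O=c1ccc2ccc(O)cc2o1 | starting material
24 | coumarin ether with silyl enol ether | C[C@@H]1C=C(O[Si](C)(C)C(C)(C)C)[C@@H]2C(C)(C)[C@@H](O[Si](C)(C)C(C)(C)C)CC[C@@]2(C)[C@@H]1COc1ccc2ccc(=O)oc2c1 | intermediate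
25 | 3-O-TBS-ferocaulidin | CC1=CC(=O)[C@@H]2C(C)(C)[C@@H](O[Si](C)(C)C(C)(C)C)CC[C@@]2(C)[C@@H]1COc1ccc2ccc(=O)oc2c1 | intermediate
26 | ferocaulidin | CC1=CC(=O)[C@@H]2C(C)(C)[C@@H](O)CC[C@@]2(C)[C@@H]1COc1ccc2ccc(=O)oc2c1 | target

Total step count: 15. Longest linear sequence: 15 steps, from methyl geranate 1 to 26.

Steps most likely to fail

Step 11.
- **What may go wrong:** The β,β-disubstituted enoyl imide may bind weakly and be poorly activated, because in the s-cis chelate its C10 methyl group points toward a ligand tert-butyl group. Protodesilylation of the diene could then outrun the cycloaddition. Facial control may also erode, because the ligand has to override any preference of the C3 silyloxy group for an equatorial place.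
- **Fallback:** Stereocontrol is moved into the substrate and activation is handed to a stoichiometric aluminium Lewis acid. The fallback sets out from keto acid 16 and comes back at alcohol 22. The mixed anhydride 18 is treated with lithiated (R)-4-benzyloxazolidin-2-one (n-BuLi, THF, −78 °C) to give the chiral keto imide F1. TBSOTf/Et3N as in step 10 gives the chiral siloxytriene F2. Me2AlCl (1.5–2 equiv, CH2Cl2, −30 °C) forms the cationic aluminium chelate, in which the benzyl group covers the Si face at C9. The auxiliary-controlled intramolecular Diels–Alder reaction then gives the chiral cycloadduct F3. LiBH4 cleavage as in step 12 removes the auxiliary and delivers 22.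

Step 10.
- **What may go wrong:** Proton removal at the neopentyl C5 may be slow, γ-deprotonation at C12 may compete and lead to the linear dienol ether, and the imide may be partly silylated.
- **Fallback:** The order of events is inverted, and a kinetic strong-base enolisation is run while the acid terminus is an inert carboxylate. The fallback sets out from keto acid 16 and comes back at 20. LDA (2.2 equiv, THF–DMPU, −78 °C) forms the carboxylate and then removes the kinetically favoured α′-proton at C5. TBSCl traps both oxygens to give the silyl ester silyl dienol ether F4. Brief K2CO3 in aqueous MeOH cleaves only the labile silyl ester and gives the siloxydiene acid F5. PivCl/Et3N gives the siloxydiene mixed anhydride F6, and lithiated 17 (n-BuLi, THF, −78 °C) converts it into 20.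

Step 13.
- **What may go wrong:** Displacement at C11 may be slow, because C11 is flanked by the quaternary C10 and the cis C8 methyl group. The alkoxyphosphonium ion could then be lost to alkylation of the hydrazide or simply persist.
- **Fallback:** The polarity of the C–O bond formation is reversed, so that no substitution at C11 is needed. The fallback sets out from 22 and comes back at 24. Alcohol 22 acts as the nucleophile in a Buchwald–Hartwig-type C–O coupling with commercial 7-bromocoumarin ([Pd(allyl)Cl]2, RockPhos, Cs2CO3, toluene, 90 °C). Oxidative addition to zerovalent palladium is followed by alkoxide exchange and reductive elimination. This gives 24 directly, and no new compound lies on the way.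

Further compounds
F1 | step 11 | (4R)-4-benzyl-3-[(2E,6S,10E)-6-(TBSO)-3,7,7-trimethyl-9-oxododeca-2,10-dienoyl]oxazolidin-2-one | C/C=C/C(=O)CC(C)(C)[C@@H](O[Si](C)(C)C(C)(C)C)CC/C(C)=C/C(=O)N1[C@H](Cc2ccccc2)COC1=O
F2 | step 11 | (4R)-4-benzyl-3-[(2E,6S,8Z,10E)-6,9-bis(TBSO)-3,7,7-trimethyldodeca-2,8,10-trienoyl]oxazolidin-2-one | C/C=C/C(O[Si](C)(C)C(C)(C)C)=C/C(C)(C)[C@@H](O[Si](C)(C)C(C)(C)C)CC/C(C)=C/C(=O)N1[C@H](Cc2ccccc2)COC1=O
F3 | step 11 | trans-fused cycloadduct carrying the (4R)-4-benzyloxazolidin-2-one at the C9 acyl group | C[C@@H]1C=C(O[Si](C)(C)C(C)(C)C)[C@@H]2C(C)(C)[C@@H](O[Si](C)(C)C(C)(C)C)CC[C@@]2(C)[C@@H]1C(=O)N1[C@H](Cc2ccccc2)COC1=O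
F4 | step 10 | tert-butyldimethylsilyl (2E,6S,8Z,10E)-6,9-bis(TBSO)-3,7,7-trimethyldodeca-2,8,10-trienoate | C/C=C/C(O[Si](C)(C)C(C)(C)C)=C/C(C)(C)[C@@H](O[Si](C)(C)C(C)(C)C)CC/C(C)=C/C(=O)O[Si](C)(C)C(C)(C)C
F5 | step 10 | (2E,6S,8Z,10E)-6,9-bis(TBSO)-3,7,7-trimethyldodeca-2,8,10-trienoic acid | C/C=C/C(O[Si](C)(C)C(C)(C)C)=C/C(C)(C)[C@@H](O[Si](C)(C)C(C)(C)C)CC/C(C)=C/C(=O)O
F6 | step 10 | mixed pivalic anhydride of F5 | C/C=C/C(O[Si](C)(C)C(C)(C)C)=C/C(C)(C)[C@@H](O[Si](C)(C)C(C)(C)C)CC/C(C)=C/C(=O)OC(=O)C(C)(C)C
F0 | step 13 | none | none
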